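## Analysis of the target

Compound 28 is a trimer of three flavan-3-ol (2-arylchroman-3-ol) units. Each unit has a benzo ring A, a dihydropyran ring C and a 3,4-dihydroxyphenyl ring B, and the units are joined by two bonds from C4 of one unit to C8 of the next. The upper unit is (−)-epicatechin, the middle unit is its 5-deoxy analogue (epifisetinidol type, ring A carrying only O1 and the C7 hydroxyl), and the lower unit is (+)-catechin. There are eight stereocentres: C2, C3 and C4 of the upper and of the middle unit are (2R,3R) with ring B cis to the C3 hydroxyl and the C4 aryl group trans to it (4β), and C2 and C3 of the lower unit are (2R,3S), trans. Eleven phenols (three catechols) make the free compound prone to oxidation and, in base, to epimerisation at C2, and the two C4–aryl bonds are cleaved by acid, so every oxygen must stay masked until a final neutral step. The main difficulty is the bond from C4 of the upper ring C to C8 of the middle ring A. This C8 lies between C7–O and C8a–O1 of a resorcinol-type ring, where a flavan-4-yl cation does not attack (it goes to C6), so the usual cation coupling of flavanol units cannot make it; in addition the middle unit has three contiguous stereocentres and no chiral-pool source. The strategy rests on that atom: the carbon between the two oxygens of a resorcinol diether is the position that ortho-lithiation reaches, so it is bonded first to the carbon that becomes upper C4, and ring C of the upper unit is then closed from the other side, by bonding C4 to C4a of the symmetric phloroglucinol-type ring A.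

## Retrosynthetic reasoning

28 from 27. Only the thirteen benzyl C–O bonds are cut. All phenols and the two outer C3 hydroxyls are carried as benzyl ethers so that one hydrogenolysis under neutral conditions releases the oxidation- and acid-sensitive trimer. The forward step has to leave the C4–aryl bonds and the benzylic C2–O1 bonds untouched.

27 from 26. The bond C4–C4a of the middle unit is cut, which opens the middle ring C to an aryl ether of an epoxy alcohol whose distal epoxide carbon already carries C8 of the lower unit. Cutting here rather than at C4–C8(lower) lets the lower unit arrive intact with its two stereocentres, and the middle C4 is set in a ring closure and not in an open chain. The forward reaction is an arene attack on the epoxide carbon with inversion; the only ring A carbon that can close a six-membered ring is the one ortho to the ether oxygen and para to the C7 benzyloxy group.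

26 from 16 and 25. The aryl ether bond O1–C2 of the middle unit is cut. The forward etherification must invert the benzylic carbinol carbon of the erythro epoxy alcohol 25, so that the threo ether results and the later ring has C2 and C3 cis.

16 from 13 via 14. These are protecting-group changes on the 2,6-dioxygenated aryl group at upper C4. One oxygen is a benzyl ether from the start and becomes the C7 oxygen of the middle unit. The other is a methoxymethyl acetal, which directs the lithiation and is removed selectively in 14 to free the oxygen that becomes middle O1. The C3 hydroxyl of 13 is benzylated first so that it cannot interfere.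

13 from 12 (key disconnection). The bond C4–C4a of the upper unit is cut. Because the bond from upper C4 to middle C8 cannot be made by electrophilic substitution, it is kept as a preformed aryl–carbon bond and ring C is closed on the other side of C4, where the nucleophile is a symmetric 3,5-bis(benzyloxy)phenyl ether with two equivalent ortho carbons. The step gains ring C and the C4 stereocentre; it has to open the trans epoxide of 12 at the benzylic carbon (six-ring closure, not five) with inversion.

12 from 9 and 11. The aryl ether bond O1–C2 of the upper unit is cut, again to be made with inversion, from the erythro epoxy alcohol 9 and the phenol 11 (from 10).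

9 from 8, 7, and then 4 and 6. The carbinol of 9 comes from chelation-controlled reduction of the epoxy ketone 8, the epoxide from face-selective nucleophilic epoxidation of the E-enone 7, and the C3–C4 bond of 7 from aldol condensation of aldehyde 4 with ketone 6 (from 5). This places all of C2, C3 and C4 of the upper unit under reagent or 1,2-substrate control.

4 from 2 and 1. The C–C bond to the formyl carbon is cut at the ring carbon between the two oxygens; it is formed through the aryllithium 3, the only practical way to substitute that position.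

25 from 24, 23, and then 22 and 6; 22 from 17. The same sequence is applied to the aldehyde 22. Its formyl group is placed on C8 of perbenzylated catechin 19 (from 17 via 18) by bromination to 20 and bromine–lithium exchange to 21.

## Alternatives that were turned down

Alternative 1: The lower ring A would be built last by cutting its bonds C8a–C8, C7–C6 and C8a–C4a. In the forward direction the siloxyalkyne A2 (a silyloxyethynyl group at 4β of the middle unit of the upper–middle dimer) is heated with the cyclobutenone A3. A Danheiser-type benzannulation (4π opening to a vinylketene, [2+2] with the alkyne, a second 4π opening, 6π closure) gives phenol A1 with the silyloxy group at C7, benzyloxy at C5 and a cinnamyl chain at C4a.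
- For: the substitution pattern of the lower ring A is fixed by the cascade, so the C8-versus-C6 question never arises, and the step is convergent. On positional control it is stronger than a Friedel–Crafts coupling.
- Against: the lower unit is (+)-catechin, which is available with both stereocentres. A1 still needs ring C of the lower unit (two stereocentres) built on the largest intermediate, and the alkyne must be placed stereoselectively at middle C4. The step also does nothing for the upper C4–middle C8 bond, which is the real problem.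
- Comparison: the chosen route gets positional control in the lower unit more cheaply, from C8 bromination of 19, and spends its key step on the bond that has no standard solution.

Alternative 2: The bond O1–C2 of the middle unit would be cut in the fully assembled trimer. Fluoride cleaves the aryl silyl ether of A5, and the ring A phenoxide opens the cis-epoxide at the benzylic C2 with inversion to give A4.
- For: the last bond forms under basic conditions that spare the interflavan bonds, and the cis-epoxide gives the 2,3-cis ring directly. The intramolecular ether formation is also insensitive to crowding at the phenol oxygen; on this point it is stronger than the chosen route, whose step 19 is an intermolecular etherification of a hindered phenol.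
- Against: A5 holds the middle C4 stereocentre in an open chain, as a carbon bearing ring A, the lower unit and the epoxide. Setting that centre acyclically, next to a Z-alkene that must be epoxidised face-selectively, is the hard part and is not solved by the key step. Under base the phenoxide may also prefer five-ring closure at C3 over six-ring closure at a carbon activated only by a dialkoxyphenyl group.
- Comparison: in place of the easy last etherification, the chosen strategy sets both C4 centres during ring closure by inversion at an epoxide, and both epoxides come from E-enones through one repeated sequence.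

Alternative 3: The bond C3–C4 of the upper unit would be cut. Dehydration of the 2-hydroxybenzhydrol A7 gives an ortho-quinone methide; the enamine from aldehyde A8 and a diarylprolinol silyl ether adds to the methide carbon, and the phenol closes to the lactol A6.
- For: one catalytic step sets C3 and C4 from achiral pieces and reaches the chroman core in fewer steps than the chosen sequence. On step count to that point it is stronger.
- Against: the methide carbon carries a twisted 2,6-disubstituted aryl ring, and the catalyst must control two centres in a crowded addition. A6 also has no ring B: the C2 aryl group would have to be added to the lactol carbon, where nucleophiles add anti to the C3 silyloxy group and give the 2,3-trans ring, so a correction at C2 or C3 would follow.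
- Comparison: the chosen route brings ring B in with ketone 6 and defines C2 by inversion in step 8, so all three centres of ring C emerge in the required relationship without later correction.

Key step: step 9

Remark on the chemistry: the poly-L-leucine epoxidations of 7 and 23 are assumed to show the facial preference known for simple chalcones ((αR,βS)-epoxy ketone); compounds 13–16 and 26 may show slowly interconverting rotamers about the C4–aryl bond, which has no stereochemical consequence.

## Route

Step 1
Reactants: 1 3-(benzyloxy)phenol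
Product: 2 1-(benzyloxy)-3-(methoxymethoxy)benzene
Conditions: MOMCl, i-Pr2NEt, CH2Cl2, 0 °C → rt
Reagents that add atoms: chloromethyl methyl ether, COCCl
Why: Williamson-type O-alkylation of the phenol; the acetal is the ortho-directing group for step 2 and can later be removed without touching benzyl ethers.

Step 2
Reactants: 2 1-(benzyloxy)-3-(methoxymethoxy)benzene
Product: 4 2-(benzyloxy)-6-(methoxymethoxy)benzaldehyde, via aryllithium 3 (not isolated)
Conditions: n-BuLi, TMEDA, THF, 0 °C; DMF, −78 °C → rt; H2O
Reagents that add atoms: N,N-dimethylformamide, CN(C)C=O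
Why: Directed ortho-metalation: both oxygen groups direct the base to the carbon between them, and formylation of the aryllithium puts a carbon substituent at the position that electrophilic substitution would avoid.

Step 3
Reactants: 5 3,4-dihydroxyacetophenone
Product: 6 3,4-bis(benzyloxy)acetophenone
Conditions: BnBr, K2CO3, DMF, 60 °C
Reagents that add atoms: benzyl bromide, BrCc1ccccc1
Why: Williamson ether synthesis on both phenols; the methyl ketone is untouched by carbonate.

Step 4
Reactants: 4 2-(benzyloxy)-6-(methoxymethoxy)benzaldehyde; 6 3,4-bis(benzyloxy)acetophenone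
Product: 7 (E)-3-[2-(benzyloxy)-6-(methoxymethoxy)phenyl]-1-[3,4-bis(benzyloxy)phenyl]prop-2-en-1-one
Conditions: KOH, EtOH/THF, rt
Reagents that add atoms: none
Why: Claisen–Schmidt condensation of a non-enolisable aldehyde with a methyl ketone; dehydration gives the E-enone, and acetal and benzyl ethers are stable to base.

Step 5
Reactants: 7 (E)-enone
Product: 8 [3,4-bis(benzyloxy)phenyl]{(2R,3S)-3-[2-(benzyloxy)-6-(methoxymethoxy)phenyl]oxiran-2-yl}methanone
Conditions: poly-L-leucine, urea–H2O2, DBU, THF, rt
Reagents that add atoms: urea–hydrogen peroxide, NC(N)=O.OO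
Why: Juliá–Colonna epoxidation: conjugate addition of hydroperoxide and ring closure give the trans epoxide, and the L-polypeptide selects the enone face that leads to the (αR,βS) epoxy ketone, fixing the future C3 and C4 of the upper unit.

Step 6
Reactants: 8 (2R,3S)-epoxy ketone
Product: 9 (S)-[3,4-bis(benzyloxy)phenyl]{(2S,3S)-3-[2-(benzyloxy)-6-(methoxymethoxy)phenyl]oxiran-2-yl}methanol (erythro)
Conditions: Zn(BH4)2, Et2O, −20 °C; H2O
Reagents that add atoms: none
Why: Chelation-controlled hydride reduction: zinc bridges the carbonyl and epoxide oxygens and hydride enters from the face away from the epoxide C–C bond, giving the erythro alcohol, whose carbinol carbon has the configuration opposite to that needed at C2.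

Step 7
Reactants: 10 phloroglucinol
Product: 11 3,5-bis(benzyloxy)phenol
Conditions: BnBr (2 equiv), K2CO3, DMF, rt
Reagents that add atoms: benzyl bromide, BrCc1ccccc1
Why: Statistical Williamson dibenzylation of the symmetric triol; mono-, di- and tribenzyl ethers differ enough in polarity to be separated, and the others can be recycled.

Step 8
Reactants: 9 erythro epoxy alcohol; 11 3,5-bis(benzyloxy)phenol
Product: 12 (2R,3S)-2-{(R)-[3,5-bis(benzyloxy)phenoxy][3,4-bis(benzyloxy)phenyl]methyl}-3-[2-(benzyloxy)-6-(methoxymethoxy)phenyl]oxirane (threo aryl ether)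
Conditions: PPh3, DIAD, toluene, 0 °C → rt
Reagents that add atoms: none
Why: Mitsunobu etherification: the phenoxide displaces the alkoxyphosphonium group with inversion, giving the threo ether with the (R) carbon that becomes C2; the neutral conditions spare the epoxide and the non-polar solvent disfavours ionisation of the benzylic centre.

Step 9
Reactants: 12 threo aryl ether of the trans-epoxy alcohol
Product: 13 5,7,3',4'-tetra-O-benzyl-4β-[2-(benzyloxy)-6-(methoxymethoxy)phenyl]epicatechin
Conditions: HFIP/CH2Cl2 (4:1), 0 °C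
Reagents that add atoms: none
Why: The strongly hydrogen-bond-donating solvent activates the epoxide oxygen and the C–O bond at the carbon benzylic to the 2,6-dioxygenated ring lengthens; one of the two equivalent carbons ortho to the ether oxygen of the 3,5-bis(benzyloxy)phenoxy ring attacks that carbon from the side opposite the departing oxygen, and proton loss restores the aromatic ring. The closest known reaction type is the intramolecular Friedel–Crafts epoxide–arene cyclisation of aryl 3-arylglycidyl ethers to trans-4-arylchroman-3-ols in fluorinated alcohols or with catalytic Lewis acid. Ring C of the upper unit (O1–C2–C3–C4–C4a–C8a) closes in the 6-endo mode by forming C4–C4a; the 5-exo alternative at C3 would give a dihydrobenzofuran and is disfavoured because C3 has no cation-stabilising group. The new stereocentre C4 is set by inversion at the epoxide carbon, so the trans epoxide gives the 3,4-trans (4β-aryl) arrangement, while C2 (from step 8) and C3 (from step 5) are carried through and make the ring 2,3-cis. The step needs site selectivity (C4 over C3), chemoselectivity for the phloroglucinol-type ring over ring B and the solvent, and stereospecific opening: the donor aryl group on C4 directs the site, the trioxygenated ring is the best nucleophile and the only one that forms a six-membered ring, the solvent is non-nucleophilic, and the symmetry of the ring makes both ortho carbons give the same product. If ionisation runs ahead of bond formation, the arene tethered through C2 still reaches C4 most easily with the C3 oxygen anti and the ortho-substituted aryl group next to the C3 hydrogen, which again leads to the trans product.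

Step 10
Reactants: 13 4β-aryl epicatechin tetrabenzyl ether
Product: 14 3,5,7,3',4'-penta-O-benzyl-4β-[2-(benzyloxy)-6-(methoxymethoxy)phenyl]epicatechin
Conditions: NaH, BnBr, n-Bu4NI (cat.), DMF, 0 °C → rt
Reagents that add atoms: benzyl bromide, BrCc1ccccc1
Why: Williamson benzylation of the secondary alkoxide; it masks the C3 hydroxyl before the silyl triflate of step 11 and the etherification of step 19, and no carbon acid in 13 is deprotonated by NaH.

Step 11
Reactants: 14 penta-O-benzyl methoxymethyl ether
Product: 16 3,5,7,3',4'-penta-O-benzyl-4β-[2-(benzyloxy)-6-hydroxyphenyl]epicatechin, via trimethylsilyl ether 15 (not isolated)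
Conditions: TMSOTf, 2,2'-bipyridyl, CH2Cl2, 0 °C → rt; H2O
Reagents that add atoms: none
Why: Silyl triflate/bipyridyl cleavage of an aromatic methoxymethyl ether: the acetal is activated by the silyl triflate, bipyridyl takes up the methoxymethyl cation, and water hydrolyses the aryl silyl ether. The medium stays non-acidic, so the acid-labile C4–aryl bond and the benzyl ethers survive.

Step 12
Reactants: 17 (+)-catechin
Product: 18 5,7,3',4'-tetra-O-benzylcatechin
Conditions: BnBr, K2CO3, DMF, rt
Reagents that add atoms: benzyl bromide, BrCc1ccccc1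
Why: Williamson benzylation of the four phenols with a weak base that leaves the secondary alcohol alone and is too mild to epimerise C2.

Step 13
Reactants: 18 5,7,3',4'-tetra-O-benzylcatechin
Product: 19 3,5,7,3',4'-penta-O-benzylcatechin
Conditions: NaH, BnBr, DMF, 0 °C → rt
Reagents that add atoms: benzyl bromide, BrCc1ccccc1
Why: Williamson benzylation of the remaining C3 alkoxide, so that no acidic proton is present in the lithiation of step 15.

Step 14
Reactants: 19 3,5,7,3',4'-penta-O-benzylcatechin
Product: 20 8-bromo-3,5,7,3',4'-penta-O-benzylcatechin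
Conditions: NBS, CH2Cl2, −40 → 0 °C
Reagents that add atoms: N-bromosuccinimide, O=C1CCC(=O)N1Br
Why: Electrophilic aromatic bromination: the trioxygenated ring A is far more nucleophilic than ring B, and in 5,7-dialkoxyflavans C8 is the preferred site over C6.

Step 15
Reactants: 20 8-bromo-3,5,7,3',4'-penta-O-benzylcatechin
Product: 22 3,5,7,3',4'-penta-O-benzylcatechin-8-carbaldehyde, via 8-lithio species 21 (not isolated)
Conditions: n-BuLi, THF, −78 °C; DMF, −78 °C → rt; H2O
Reagents that add atoms: N,N-dimethylformamide, CN(C)C=O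
Why: Bromine–lithium exchange followed by formylation; the position is fixed by the bromide, and the low temperature prevents reaction of the aryllithium with the neighbouring benzyl ethers.

Step 16
Reactants: 22 catechin-8-carbaldehyde; 6 3,4-bis(benzyloxy)acetophenone
Product: 23 (E)-1-[3,4-bis(benzyloxy)phenyl]-3-(3,5,7,3',4'-penta-O-benzylcatechin-8-yl)prop-2-en-1-one
Conditions: KOH, EtOH/THF, rt → 40 °C
Reagents that add atoms: none
Why: Claisen–Schmidt condensation as in step 4; the benzylated catechin has no base-labile centre, since C2 epimerises only when the para phenol is free.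

Step 17
Reactants: 23 (E)-enone
Product: 24 [3,4-bis(benzyloxy)phenyl][(2R,3S)-3-(3,5,7,3',4'-penta-O-benzylcatechin-8-yl)oxiran-2-yl]methanone
Conditions: poly-L-leucine, urea–H2O2, DBU, THF, rt
Reagents that add atoms: urea–hydrogen peroxide, NC(N)=O.OO
Why: Juliá–Colonna epoxidation as in step 5; the polypeptide is expected to override the remote stereocentres of the catechin and to give the (αR,βS) trans epoxide, the future C3 and C4 of the middle unit.

Step 18
Reactants: 24 (2R,3S)-epoxy ketone
Product: 25 (S)-[3,4-bis(benzyloxy)phenyl][(2S,3S)-3-(3,5,7,3',4'-penta-O-benzylcatechin-8-yl)oxiran-2-yl]methanol (erythro)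
Conditions: Zn(BH4)2, Et2O/THF, −40 °C; H2O
Reagents that add atoms: none
Why: Chelation-controlled reduction as in step 6 gives the erythro alcohol; the low temperature and aprotic medium protect the electron-rich epoxide.

Step 19
Reactants: 16 phenol of the upper unit; 25 erythro epoxy alcohol of the lower unit
Product: 26 3,5,7,3',4'-penta-O-benzyl-4β-{2-(benzyloxy)-6-[(R)-[3,4-bis(benzyloxy)phenyl]{(2R,3S)-3-(3,5,7,3',4'-penta-O-benzylcatechin-8-yl)oxiran-2-yl}methoxy]phenyl}epicatechin (threo aryl ether)
Conditions: PPh3, DIAD, toluene (concentrated), 0 °C → rt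
Reagents that add atoms: none
Why: Mitsunobu etherification with inversion at the carbinol carbon, as in step 8, gives the threo ether whose (R) carbon becomes C2 of the middle unit; the phenol has one free ortho position, and a concentrated solution is used because its other ortho position carries the flavanyl group.

Step 20
Reactants: 26 threo aryl ether
Product: 27 3,5,7,3',4'-penta-O-benzylepicatechin-(4β→8)-7,3',4'-tri-O-benzylepifisetinidol-(4β→8)-3,5,7,3',4'-penta-O-benzylcatechin
Conditions: HFIP/CH2Cl2, −20 → 0 °C
Reagents that add atoms: none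
Why: The epoxide–arene cyclisation of step 9 is repeated: the ring A carbon ortho to the ether oxygen and para to the C7 benzyloxy group attacks the epoxide carbon that bears the trioxygenated catechin ring, in the 6-endo mode and with inversion. This forms C4–C4a of the middle unit and sets its 4β-aryl centre next to the cis C2/C3 pair.

Step 21
Reactants: 27 tridecabenzyl trimer
Product: 28 epicatechin-(4β→8)-epifisetinidol-(4β→8)-catechin (CNP0270097.1)
Conditions: H2 (1 atm), Pd(OH)2/C, THF/MeOH/H2O, rt
Reagents that add atoms: none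
Why: Hydrogenolysis of all thirteen benzyl ethers under neutral conditions; the C4–aryl bonds and the ring C2–O1 bonds of flavans are retained under such mild conditions, and no stereocentre is touched.

## Compound list

1 | 3-(benzyloxy)phenol | Oc1cccc(OCc2ccccc2)c1 | starting material
2 | 1-(benzyloxy)-3-(methoxymethoxy)benzene | COCOc1cccc(OCc2ccccc2)c1 | intermediate
3 | [2-(benzyloxy)-6-(methoxymethoxy)phenyl]lithium | COCOc1cccc(OCc2ccccc2)c1[Li] | intermediate
4 | 2-(benzyloxy)-6-(methoxymethoxy)benzaldehyde | COCOc1cccc(OCc2ccccc2)c1C=O | intermediate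
5 | 3,4-dihydroxyacetophenone | CC(=O)c1ccc(O)c(O)c1 | starting material
6 | 3,4-bis(benzyloxy)acetophenone | CC(=O)c1ccc(OCc2ccccc2)c(OCc2ccccc2)c1 | intermediate
7 | (E)-3-[2-(benzyloxy)-6-(methoxymethoxy)phenyl]-1-[3,4-bis(benzyloxy)phenyl]prop-2-en-1-one | O=C(/C=C/c1c(OCOC)cccc1OCc1ccccc1)c1ccc(OCc2ccccc2)c(OCc2ccccc2)c1 | intermediate
8 | [3,4-bis(benzyloxy)phenyl]{(2R,3S)-3-[2-(benzyloxy)-6-(methoxymethoxy)phenyl]oxiran-2-yl}methanone | O=C(c1ccc(OCc2ccccc2)c(OCc2ccccc2)c1)[C@@H]1O[C@H]1c1c(OCOC)cccc1OCc1ccccc1 | intermediate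
9 | (S)-[3,4-bis(benzyloxy)phenyl]{(2S,3S)-3-[2-(benzyloxy)-6-(methoxymethoxy)phenyl]oxiran-2-yl}methanol (erythro) | O[C@@H](c1ccc(OCc2ccccc2)c(OCc2ccccc2)c1)[C@@H]1O[C@H]1c1c(OCOC)cccc1OCc1ccccc1 | intermediate
10 | phloroglucinol | Oc1cc(O)cc(O)c1 | starting material
11 | 3,5-bis(benzyloxy)phenol | Oc1cc(OCc2ccccc2)cc(OCc2ccccc2)c1 | intermediate
12 | (2R,3S)-2-{(R)-[3,5-bis(benzyloxy)phenoxy][3,4-bis(benzyloxy)phenyl]methyl}-3-[2-(benzyloxy)-6-(methoxymethoxy)phenyl]oxirane (threo aryl ether of the trans-epoxy alcohol) | c1ccccc1COc1cc(OCc2ccccc2)cc(c1)O[C@H](c1ccc(OCc2ccccc2)c(OCc2ccccc2)c1)[C@@H]1O[C@H]1c1c(OCOC)cccc1OCc1ccccc1 | intermediate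
13 | 5,7,3',4'-tetra-O-benzyl-4β-[2-(benzyloxy)-6-(methoxymethoxy)phenyl]epicatechin ((2R,3R), 2,3-cis, 3,4-trans) | c1ccccc1COc1cc(OCc2ccccc2)c2c(c1)O[C@H](c1ccc(OCc3ccccc3)c(OCc3ccccc3)c1)[C@H](O)[C@H]2c1c(OCOC)cccc1OCc1ccccc1 | intermediate
14 | 3,5,7,3',4'-penta-O-benzyl-4β-[2-(benzyloxy)-6-(methoxymethoxy)phenyl]epicatechin | c1ccccc1COc1cc(OCc2ccccc2)c2c(c1)O[C@H](c1ccc(OCc3ccccc3)c(OCc3ccccc3)c1)[C@H](OCc1ccccc1)[C@H]2c1c(OCOC)cccc1OCc1ccccc1 | intermediate
15 | 3,5,7,3',4'-penta-O-benzyl-4β-[2-(benzyloxy)-6-(trimethylsilyloxy)phenyl]epicatechin | c1ccccc1COc1cc(OCc2ccccc2)c2c(c1)O[C@H](c1ccc(OCc3ccccc3)c(OCc3ccccc3)c1)[C@H](OCc1ccccc1)[C@H]2c1c(O[Si](C)(C)C)cccc1OCc1ccccc1 | intermediate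
16 | 3,5,7,3',4'-penta-O-benzyl-4β-[2-(benzyloxy)-6-hydroxyphenyl]epicatechin | c1ccccc1COc1cc(OCc2ccccc2)c2c(c1)O[C@H](c1ccc(OCc3ccccc3)c(OCc3ccccc3)c1)[C@H](OCc1ccccc1)[C@H]2c1c(O)cccc1OCc1ccccc1 | intermediate
17 | (+)-catechin | Oc1cc(O)c2c(c1)O[C@H](c1ccc(O)c(O)c1)[C@@H](O)C2 | starting material
18 | 5,7,3',4'-tetra-O-benzylcatechin | c1ccccc1COc1cc(OCc2ccccc2)c2c(c1)O[C@H](c1ccc(OCc3ccccc3)c(OCc3ccccc3)c1)[C@@H](O)C2 | intermediate
19 | 3,5,7,3',4'-penta-O-benzylcatechin | c1ccccc1COc1cc(OCc2ccccc2)c2c(c1)O[C@H](c1ccc(OCc3ccccc3)c(OCc3ccccc3)c1)[C@@H](OCc1ccccc1)C2 | intermediate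
20 | 8-bromo-3,5,7,3',4'-penta-O-benzylcatechin | c1ccccc1COc1cc(OCc2ccccc2)c2c(c1Br)O[C@H](c1ccc(OCc3ccccc3)c(OCc3ccccc3)c1)[C@@H](OCc1ccccc1)C2 | intermediate
21 | 8-lithio-3,5,7,3',4'-penta-O-benzylcatechin | c1ccccc1COc1cc(OCc2ccccc2)c2c(c1[Li])O[C@H](c1ccc(OCc3ccccc3)c(OCc3ccccc3)c1)[C@@H](OCc1ccccc1)C2 | intermediate
22 | 3,5,7,3',4'-penta-O-benzylcatechin-8-carbaldehyde | c1ccccc1COc1cc(OCc2ccccc2)c2c(c1C=O)O[C@H](c1ccc(OCc3ccccc3)c(OCc3ccccc3)c1)[C@@H](OCc1ccccc1)C2 | intermediate
23 | (E)-1-[3,4-bis(benzyloxy)phenyl]-3-(3,5,7,3',4'-penta-O-benzylcatechin-8-yl)prop-2-en-1-one | c1ccccc1COc1cc(OCc2ccccc2)c2c(c1/C=C/C(=O)c1ccc(OCc3ccccc3)c(OCc3ccccc3)c1)O[C@H](c1ccc(OCc3ccccc3)c(OCc3ccccc3)c1)[C@@H](OCc1ccccc1)C2 | intermediate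
24 | [3,4-bis(benzyloxy)phenyl][(2R,3S)-3-(3,5,7,3',4'-penta-O-benzylcatechin-8-yl)oxiran-2-yl]methanone | c1ccccc1COc1cc(OCc2ccccc2)c2c(c1[C@@H]4O[C@H]4C(=O)c1ccc(OCc3ccccc3)c(OCc3ccccc3)c1)O[C@H](c1ccc(OCc3ccccc3)c(OCc3ccccc3)c1)[C@@H](OCc1ccccc1)C2 | intermediate
25 | (S)-[3,4-bis(benzyloxy)phenyl][(2S,3S)-3-(3,5,7,3',4'-penta-O-benzylcatechin-8-yl)oxiran-2-yl]methanol (erythro) | c1ccccc1COc1cc(OCc2ccccc2)c2c(c1[C@@H]4O[C@H]4[C@@H](O)c1ccc(OCc3ccccc3)c(OCc3ccccc3)c1)O[C@H](c1ccc(OCc3ccccc3)c(OCc3ccccc3)c1)[C@@H](OCc1ccccc1)C2 | intermediate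
26 | 3,5,7,3',4'-penta-O-benzyl-4β-{2-(benzyloxy)-6-[(R)-[3,4-bis(benzyloxy)phenyl]{(2R,3S)-3-(3,5,7,3',4'-penta-O-benzylcatechin-8-yl)oxiran-2-yl}methoxy]phenyl}epicatechin (threo aryl ether) | c1ccccc1COc1cc(OCc2ccccc2)c2c(c1)O[C@H](c1ccc(OCc3ccccc3)c(OCc3ccccc3)c1)[C@H](OCc1ccccc1)[C@H]2c1c(O[C@H](c2ccc(OCc3ccccc3)c(OCc3ccccc3)c2)[C@@H]2O[C@H]2c2c(OCc3ccccc3)cc(OCc3ccccc3)c3c2O[C@H](c2ccc(OCc4ccccc4)c(OCc4ccccc4)c2)[C@@H](OCc2ccccc2)C3)cccc1OCc1ccccc1 | intermediate
27 | 3,5,7,3',4'-penta-O-benzylepicatechin-(4β→8)-7,3',4'-tri-O-benzylepifisetinidol-(4β→8)-3,5,7,3',4'-penta-O-benzylcatechin (free 3-OH on the middle unit) | c1ccccc1COc1cc(OCc2ccccc2)c2c(c1)O[C@H](c1ccc(OCc3ccccc3)c(OCc3ccccc3)c1)[C@H](OCc1ccccc1)[C@H]2c1c(OCc2ccccc2)ccc2c1O[C@H](c1ccc(OCc3ccccc3)c(OCc3ccccc3)c1)[C@H](O)[C@H]2c1c(OCc2ccccc2)cc(OCc2ccccc2)c2c1O[C@H](c1ccc(OCc3ccccc3)c(OCc3ccccc3)c1)[C@@H](OCc1ccccc1)C2 | intermediate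
28 | epicatechin-(4β→8)-epifisetinidol-(4β→8)-catechin (CNP0270097.1) | Oc1cc(O)c2c(c1)O[C@H](c1ccc(O)c(O)c1)[C@H](O)[C@H]2c1c(O)ccc2c1O[C@H](c1ccc(O)c(O)c1)[C@H](O)[C@H]2c1c(O)cc(O)c2c1O[C@H](c1ccc(O)c(O)c1)[C@@H](O)C2 | target

## Step count and least certain steps

Total step count: 21. Longest linear sequence: 12 steps (1 → 2 → 4 → 7 → 8 → 9 → 12 → 13 → 14 → 16 → 26 → 27 → 28, steps 1, 2, 4, 5, 6, 8, 9, 10, 11, 19, 20, 21).

Step 9 (key step). The most likely failure is ionisation of the epoxide running ahead of ring closure. The donor aryl group makes the benzylic cation easy to form, and a 1,2-hydride shift to a ketone (Meinwald rearrangement), participation of an ortho ether oxygen, or attack on the wrong face of a free cation (erosion of the 3,4-trans relationship) can then compete with the six-ring closure. Fallback, from 12 back to the route at 14: the opening and the closure are separated. Acid-catalysed methanolysis of 12 (MeOH, PPTS, 0 °C) opens the epoxide at the benzylic carbon to the (1R,2R,3R) benzylic methyl ether F1, and the liberated hydroxyl is benzylated (NaH, BnBr) to the benzyl ether F2. BF3·OEt2 in CH2Cl2 at −78 °C then ionises the benzylic methyl ether and the phloroglucinol-type ring closes ring C in a Friedel–Crafts alkylation to give 14 directly. With the C3 oxygen capped, the shift to a ketone is no longer possible, and the configuration at the methoxy carbon is immaterial because it is lost on ionisation.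

Step 19. The most likely failure is a slow or failed displacement. The phenol oxygen of 16 is shielded by the neighbouring flavanyl group and the carbinol of 25 is flanked by two large groups, so elimination or ionisation of the activated benzylic alcohol can overtake the substitution. Fallback, from 4 and 25 back to the route at 28: the order of assembly is reversed so that both etherifications use unhindered phenols.
- The acetal of 4 is removed (HCl, MeOH) to give 2-(benzyloxy)-6-hydroxybenzaldehyde F3.
- Mitsunobu reaction of F3 with 25 gives the aldehyde ether F4, and the fluoroalcohol cyclisation closes the middle ring C to the middle–lower dimer aldehyde F5 (attack through the ring carbon para to the benzyloxy group).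
- Benzylation of the C3 hydroxyl gives F6, and Claisen–Schmidt condensation with 6 gives the enone F7.
- Poly-L-leucine epoxidation gives the (2R,3S)-epoxy ketone F8, and Zn(BH4)2 reduction gives the erythro epoxy alcohol F9.
- Mitsunobu reaction with 11 gives the threo aryl ether F10, and the epoxide–arene closure of the upper ring C, now the last skeletal step, gives the tridecabenzyl trimer F11 with a free upper 3-OH.
- Hydrogenolysis of F11 over Pd(OH)2/C gives 28.

Step 20. The epoxide of 26 carries a trioxygenated aryl group and opens very easily, while the attacking ring A has only two donor oxygens. The likely failure is rearrangement or loss of configuration at C4 of a long-lived cation before the ring closes; the same lability may already cause losses during steps 17–19. Fallback, from 26 back to the route at 27: the cation is first trapped by a sulfur nucleophile. Opening of 26 in the presence of excess 4-methylbenzenethiol (HFIP/CH2Cl2, −20 °C) gives the benzylic 4-methylphenyl sulfide F12, a stable compound that can be purified. The thiophilic salt AgBF4 in THF/CH2Cl2 at −40 → 0 °C then releases the cation under neutral conditions for the Friedel–Crafts closure to 27, as in the classical activation of flavan 4-thioethers.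

Step 17. The enone 23 is deactivated by the trioxygenated ring, is hindered on both sides of the β-carbon and carries remote stereocentres. The likely failure is slow conversion, or poor facial selectivity if the substrate is mismatched with the polypeptide. Fallback, from 23 back to the route at 25: the epoxide is introduced by a hydroxyl-directed electrophilic epoxidation in place of the nucleophilic one. Luche reduction of 23 (NaBH4, CeCl3·7H2O, MeOH/THF, −20 °C) gives the allylic alcohol F13 as a mixture of carbinol epimers. Sharpless epoxidation (Ti(OiPr)4, L-(+)-diisopropyl tartrate, t-BuOOH, 4 Å molecular sieves, CH2Cl2, −25 °C) then converts the epimer that is matched with the tartrate into the erythro epoxy alcohol 25, as in a kinetic resolution, while the other epimer is left and can be reoxidised to 23 with MnO2.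

## Further compounds

F1 | step 9 | (1R,2R,3R)-3-[2-(benzyloxy)-6-(methoxymethoxy)phenyl]-1-[3,5-bis(benzyloxy)phenoxy]-1-[3,4-bis(benzyloxy)phenyl]-3-methoxypropan-2-ol | c1ccccc1COc1cc(OCc2ccccc2)cc(c1)O[C@H](c1ccc(OCc2ccccc2)c(OCc2ccccc2)c1)[C@H](O)[C@H](OC)c1c(OCOC)cccc1OCc1ccccc1
F2 | step 9 | benzyl ether of F1 at the C2 hydroxyl, (1R,2R,3R) | c1ccccc1COc1cc(OCc2ccccc2)cc(c1)O[C@H](c1ccc(OCc2ccccc2)c(OCc2ccccc2)c1)[C@H](OCc1ccccc1)[C@H](OC)c1c(OCOC)cccc1OCc1ccccc1
F3 | step 19 | 2-(benzyloxy)-6-hydroxybenzaldehyde | O=Cc1c(O)cccc1OCc1ccccc1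
F4 | step 19 | 2-(benzyloxy)-6-[(R)-[3,4-bis(benzyloxy)phenyl]{(2R,3S)-3-(3,5,7,3',4'-penta-O-benzylcatechin-8-yl)oxiran-2-yl}methoxy]benzaldehyde | O=Cc1c(O[C@H](c2ccc(OCc3ccccc3)c(OCc3ccccc3)c2)[C@@H]2O[C@H]2c2c(OCc3ccccc3)cc(OCc3ccccc3)c3c2O[C@H](c2ccc(OCc4ccccc4)c(OCc4ccccc4)c2)[C@@H](OCc2ccccc2)C3)cccc1OCc1ccccc1
F5 | step 19 | 8-formyl-7,3',4'-tri-O-benzylepifisetinidol-(4β→8)-3,5,7,3',4'-penta-O-benzylcatechin | O=Cc1c(OCc2ccccc2)ccc2c1O[C@H](c1ccc(OCc3ccccc3)c(OCc3ccccc3)c1)[C@H](O)[C@H]2c1c(OCc2ccccc2)cc(OCc2ccccc2)c2c1O[C@H](c1ccc(OCc3ccccc3)c(OCc3ccccc3)c1)[C@@H](OCc1ccccc1)C2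
F6 | step 19 | 8-formyl-3,7,3',4'-tetra-O-benzylepifisetinidol-(4β→8)-3,5,7,3',4'-penta-O-benzylcatechin | O=Cc1c(OCc2ccccc2)ccc2c1O[C@H](c1ccc(OCc3ccccc3)c(OCc3ccccc3)c1)[C@H](OCc1ccccc1)[C@H]2c1c(OCc2ccccc2)cc(OCc2ccccc2)c2c1O[C@H](c1ccc(OCc3ccccc3)c(OCc3ccccc3)c1)[C@@H](OCc1ccccc1)C2
F7 | step 19 | (E)-enone from F6 and 6, with the 3-[3,4-bis(benzyloxy)phenyl]-3-oxoprop-1-enyl group at C8 of the middle unit | O=C(c1ccc(OCc2ccccc2)c(OCc2ccccc2)c1)/C=C/c1c(OCc2ccccc2)ccc2c1O[C@H](c1ccc(OCc3ccccc3)c(OCc3ccccc3)c1)[C@H](OCc1ccccc1)[C@H]2c1c(OCc2ccccc2)cc(OCc2ccccc2)c2c1O[C@H](c1ccc(OCc3ccccc3)c(OCc3ccccc3)c1)[C@@H](OCc1ccccc1)C2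
F8 | step 19 | (2R,3S)-epoxy ketone of F7 | O=C(c1ccc(OCc2ccccc2)c(OCc2ccccc2)c1)[C@@H]1O[C@H]1c1c(OCc2ccccc2)ccc2c1O[C@H](c1ccc(OCc3ccccc3)c(OCc3ccccc3)c1)[C@H](OCc1ccccc1)[C@H]2c1c(OCc2ccccc2)cc(OCc2ccccc2)c2c1O[C@H](c1ccc(OCc3ccccc3)c(OCc3ccccc3)c1)[C@@H](OCc1ccccc1)C2
F9 | step 19 | erythro epoxy alcohol from F8, (S)-carbinol and (2S,3S)-oxirane | O[C@@H](c1ccc(OCc2ccccc2)c(OCc2ccccc2)c1)[C@@H]1O[C@H]1c1c(OCc2ccccc2)ccc2c1O[C@H](c1ccc(OCc3ccccc3)c(OCc3ccccc3)c1)[C@H](OCc1ccccc1)[C@H]2c1c(OCc2ccccc2)cc(OCc2ccccc2)c2c1O[C@H](c1ccc(OCc3ccccc3)c(OCc3ccccc3)c1)[C@@H](OCc1ccccc1)C2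
F10 | step 19 | threo 3,5-bis(benzyloxy)phenyl ether of F9, (R)-ether carbon and (2R,3S)-oxirane | c1ccccc1COc1cc(OCc2ccccc2)cc(c1)O[C@H](c1ccc(OCc2ccccc2)c(OCc2ccccc2)c1)[C@@H]1O[C@H]1c1c(OCc2ccccc2)ccc2c1O[C@H](c1ccc(OCc3ccccc3)c(OCc3ccccc3)c1)[C@H](OCc1ccccc1)[C@H]2c1c(OCc2ccccc2)cc(OCc2ccccc2)c2c1O[C@H](c1ccc(OCc3ccccc3)c(OCc3ccccc3)c1)[C@@H](OCc1ccccc1)C2
F11 | step 19 | 5,7,3',4'-tetra-O-benzylepicatechin-(4β→8)-3,7,3',4'-tetra-O-benzylepifisetinidol-(4β→8)-3,5,7,3',4'-penta-O-benzylcatechin (free 3-OH on the upper unit) | c1ccccc1COc1cc(OCc2ccccc2)c2c(c1)O[C@H](c1ccc(OCc3ccccc3)c(OCc3ccccc3)c1)[C@H](O)[C@H]2c1c(OCc2ccccc2)ccc2c1O[C@H](c1ccc(OCc3ccccc3)c(OCc3ccccc3)c1)[C@H](OCc1ccccc1)[C@H]2c1c(OCc2ccccc2)cc(OCc2ccccc2)c2c1O[C@H](c1ccc(OCc3ccccc3)c(OCc3ccccc3)c1)[C@@H](OCc1ccccc1)C2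
F12 | step 20 | 16 etherified at its phenol oxygen with the (1R,2S,3R)-1-[3,4-bis(benzyloxy)phenyl]-2-hydroxy-3-(4-methylphenylsulfanyl)-3-(3,5,7,3',4'-penta-O-benzylcatechin-8-yl)propyl group (sulfide carbon drawn as the inversion product; either epimer serves) | c1ccccc1COc1cc(OCc2ccccc2)c2c(c1)O[C@H](c1ccc(OCc3ccccc3)c(OCc3ccccc3)c1)[C@H](OCc1ccccc1)[C@H]2c1c(O[C@H](c2ccc(OCc3ccccc3)c(OCc3ccccc3)c2)[C@H](O)[C@H](Sc2ccc(C)cc2)c2c(OCc3ccccc3)cc(OCc3ccccc3)c3c2O[C@H](c2ccc(OCc4ccccc4)c(OCc4ccccc4)c2)[C@@H](OCc2ccccc2)C3)cccc1OCc1ccccc1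
F13 | step 17 | (E)-1-[3,4-bis(benzyloxy)phenyl]-3-(3,5,7,3',4'-penta-O-benzylcatechin-8-yl)prop-2-en-1-ol (both carbinol epimers) | c1ccccc1COc1cc(OCc2ccccc2)c2c(c1/C=C/C(O)c1ccc(OCc3ccccc3)c(OCc3ccccc3)c1)O[C@H](c1ccc(OCc3ccccc3)c(OCc3ccccc3)c1)[C@@H](OCc1ccccc1)C2
A1 | alternative 1 | benzyl-protected upper–middle dimer carrying at middle C4β a 4-(benzyloxy)-3-[(E)-3-(3,4-bis(benzyloxy)phenyl)prop-2-enyl]-2-hydroxy-6-(triisopropylsilyloxy)phenyl group (lower ring A as free phenol) | c9ccccc9COc1cc(OCc9ccccc9)c2c(c1)O[C@H](c7ccc(OCc9ccccc9)c(OCc9ccccc9)c7)[C@H](OCc9ccccc9)[C@H]2c1c(OCc9ccccc9)ccc2c1O[C@H](c7ccc(OCc9ccccc9)c(OCc9ccccc9)c7)[C@H](OCc9ccccc9)[C@H]2c1c(O[Si](C(C)C)(C(C)C)C(C)C)cc(OCc9ccccc9)c(C/C=C/c7ccc(OCc9ccccc9)c(OCc9ccccc9)c7)c1O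
A2 | alternative 1 | benzyl-protected upper–middle dimer carrying a (triisopropylsilyloxy)ethynyl group at middle C4β | c9ccccc9COc1cc(OCc9ccccc9)c2c(c1)O[C@H](c7ccc(OCc9ccccc9)c(OCc9ccccc9)c7)[C@H](OCc9ccccc9)[C@H]2c1c(OCc9ccccc9)ccc2c1O[C@H](c7ccc(OCc9ccccc9)c(OCc9ccccc9)c7)[C@H](OCc9ccccc9)[C@H]2C#CO[Si](C(C)C)(C(C)C)C(C)C
A3 | alternative 1 | 3-(benzyloxy)-4-[(E)-3-(3,4-bis(benzyloxy)phenyl)prop-2-en-1-yl]cyclobut-2-en-1-one (racemic) | O=C1C=C(OCc2ccccc2)C1C/C=C/c1ccc(OCc2ccccc2)c(OCc2ccccc2)c1
A4 | alternative 2 | benzyl-protected trimer with a free 3-OH on the middle unit and all other hydroxyls benzylated | c9ccccc9COc1cc(OCc9ccccc9)c2c(c1)O[C@H](c7ccc(OCc9ccccc9)c(OCc9ccccc9)c7)[C@H](OCc9ccccc9)[C@H]2c1c(OCc9ccccc9)ccc2c1O[C@H](c7ccc(OCc9ccccc9)c(OCc9ccccc9)c7)[C@H](O)[C@H]2c1c(OCc9ccccc9)cc(OCc9ccccc9)c2c1O[C@H](c7ccc(OCc9ccccc9)c(OCc9ccccc9)c7)[C@@H](OCc9ccccc9)C2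
A5 | alternative 2 | ring-opened precursor of A4: middle ring A as tert-butyldimethylsilyl ether, its benzylic carbon bearing the lower unit and a cis-3-[3,4-bis(benzyloxy)phenyl]oxiran-2-yl group | c1ccccc1COc1cc(OCc2ccccc2)c2c(c1)O[C@H](c1ccc(OCc3ccccc3)c(OCc3ccccc3)c1)[C@H](OCc1ccccc1)[C@H]2c1c(OCc2ccccc2)ccc(c1O[Si](C)(C)C(C)(C)C)[C@H](c1c(OCc2ccccc2)cc(OCc2ccccc2)c2c1O[C@H](c1ccc(OCc3ccccc3)c(OCc3ccccc3)c1)[C@@H](OCc1ccccc1)C2)[C@H]1O[C@H]1c1ccc(OCc2ccccc2)c(OCc2ccccc2)c1
A6 | alternative 3 | 3,4-trans-5,7-bis(benzyloxy)-3-(tert-butyldimethylsilyloxy)-4-[2,6-bis(methoxymethoxy)phenyl]chroman-2-ol (anomeric mixture) | c9ccccc9COc1cc(OCc9ccccc9)c2c(c1)OC(O)[C@H](O[Si](C)(C)C(C)(C)C)[C@H]2c1c(OCOC)cccc1OCOC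
A7 | alternative 3 | 3,5-bis(benzyloxy)-2-{[2,6-bis(methoxymethoxy)phenyl](hydroxy)methyl}phenol | Oc1cc(OCc2ccccc2)cc(OCc2ccccc2)c1C(O)c1c(OCOC)cccc1OCOC
A8 | alternative 3 | (tert-butyldimethylsilyloxy)acetaldehyde | O=CCO[Si](C)(C)C(C)(C)C
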